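**Retrosynthetic overview**
1. Feature: in the tetrahydrofuran ring (O1, C2–C5, with C2 the veratryl carbon) C5 is bonded only to O1, C4, the syringyl ring and H. It is therefore a masked aldehyde carbon that can be inserted between an oxygen on C2 and a nucleophilic C4.
2. Endgame: the phenol comes from its benzyl ether. The C4 methyl comes from CH2OMs, then CH2OH, then CHO, which is what remains of an enol ether.
3. Key cut: C5–O1 and C4–C5 are broken together. This gives O-benzylsyringaldehyde (one carbon) and the four-atom unit O1–C2–C3–C4 as an anti γ-silyloxy methyl enol ether. This (4+1) closure forms the only ring built in the synthesis.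
4. The enol ether comes from veratraldehyde by catalytic asymmetric anti-crotylation (sets C2, C3 and the absolute configuration), silylation, alkene cleavage and a methoxymethylene Wittig reaction.
5. Stereo plan: C5 is set by kinetic closure (2,5-cis). C4 is set by base equilibration of the formyl-bearing carbon directly afterwards.

Key step: step 6

Numbering: the target locants O1, C2 (veratryl-bearing), C3, C4 and C5 (syringyl-bearing) are used for all intermediates, including the open-chain ones.
Assumption: the (S) antipode of the TRIP phosphoric acid is taken to send the crotyl group to the Si face of the aromatic aldehyde; if the sense of induction were the opposite, the (R) acid would be used and nothing else changes.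

Step 1
Reactants: 1 veratraldehyde; 2 (E)-crotylboronic acid pinacol ester
Product: 3 (1S,2S)-1-(3,4-dimethoxyphenyl)-2-methylbut-3-en-1-ol (anti)
Conditions: (S)-TRIP phosphoric acid (5 mol %), toluene, −30 °C; aqueous work-up
Reagents that add atoms: none
Why: Chiral phosphoric acid-catalysed crotylboration runs through a closed chair (Zimmerman–Traxler) transition state in which the E-crotyl geometry gives the anti C2/C3 pair and the catalyst pocket selects the Si face of the aldehyde, so C2 (S) and C3 (S) are both set here.

Step 2
Reactants: 3 anti homoallylic alcohol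
Product: 4 triethylsilyl ether of 3
Conditions: TESCl, imidazole, CH2Cl2, 0 °C to rt
Reagents that add atoms: chlorotriethylsilane, CC[Si](Cl)(CC)CC
Why: Standard silylation of a secondary alcohol that touches no stereocentre; TES is chosen because it survives the next two steps yet is labile enough to leave oxygen in step 6.

Step 3
Reactants: 4 TES-protected homoallylic alcohol
Product: 5 (2R,3S)-3-(3,4-dimethoxyphenyl)-2-methyl-3-(triethylsilyloxy)propanal
Conditions: OsO4 (2 mol %), NaIO4, 2,6-lutidine, dioxane–H2O (3:1), rt
Reagents that add atoms: sodium periodate, [Na+].[O-]I(=O)(=O)=O (terminal oxygen source); osmium tetroxide, O=[Os](=O)(=O)=O (catalytic oxygen carrier)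
Why: Lemieux–Johnson cleavage attacks only the terminal alkene and spares the electron-rich ring that ozone could touch, and lutidine keeps the medium near neutral so that C3 (descriptor changes to R by priority only) and the TES ether hold.

Step 4
Reactants: 5 β-silyloxy-α-methyl aldehyde; 6 (methoxymethyl)triphenylphosphonium chloride
Product: 7 (1S,2S)-1-(3,4-dimethoxyphenyl)-4-methoxy-2-methylbut-3-enyl triethylsilyl ether (E/Z mixture; E isomer drawn)
Conditions: 6, KHMDS, THF, 0 °C; then 5, −78 to 0 °C; Et3N-washed silica
Reagents that add atoms: none
Why: Wittig methoxymethylenation with the non-stabilised ylide is fast in the cold, so α-epimerisation and β-elimination of silanolate should not compete, and the E/Z mixture is used as such because the geometry can influence only C4, which is equilibrated in step 6.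

Step 5
Reactants: 8 syringaldehyde
Product: 9 O-benzylsyringaldehyde (4-benzyloxy-3,5-dimethoxybenzaldehyde)
Conditions: BnBr, K2CO3, DMF, 60 °C
Reagents that add atoms: benzyl bromide, BrCc1ccccc1
Why: Williamson ether synthesis on an acidic, para-formyl phenol; the phenoxide is the only nucleophile present.

Step 6
Reactants: 7 anti γ-silyloxy methyl enol ether; 9 O-benzylsyringaldehyde
Product: 13 (2S,3S,4R,5R)-5-(4-benzyloxy-3,5-dimethoxyphenyl)-2-(3,4-dimethoxyphenyl)-4-formyl-3-methyltetrahydrofuran, via oxocarbenium triflate 10 (not isolated), via methoxycarbenium triflate 11 (not isolated), via 4-epi-aldehyde 12 (not isolated)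
Conditions: 2,6-di-tert-butyl-4-methylpyridine (0.3 equiv), TMSOTf (1.1 equiv, slow addition), CH2Cl2 (0.02 M), −78 °C; sat. aq NaHCO3; crude: DBU (0.2 equiv), CH2Cl2, rt
Reagents that add atoms: water, O
Why: TMSOTf silylates aldehyde 9, the silyl ether oxygen of 7 adds and Et3SiOSiMe3 departs, which gives the aryl-stabilised (E)-oxocarbenium ion 10 (new C5–O1 bond) in a medium free of water and protons; the TES ether is used instead of the free alcohol because a free γ-hydroxy enol ether would close onto its own protonated enol ether to a 2-methoxytetrahydrofuran. The electron-rich enol ether carbon C4 then attacks C5 (new C4–C5 bond) and closes the tetrahydrofuran, 5-endo-trig with respect to C5=O1+ and exo with respect to the enol ether, and the methoxycarbenium ion 11 left on the side chain is hydrolysed to the formyl group on bicarbonate work-up. The closest known reaction types are the Lewis acid induced [1,3] O-to-C ring contraction of cyclic vinyl acetals (4,5-dihydro-1,3-dioxepines to tetrahydrofuran-3-carbaldehydes) and the BF3-mediated condensation of 4-hydroxy-1-alkenyl carbamates with aldehydes, which pass through the same oxocarbenium/enol pair and the same closure mode. C5 is set kinetically: in the envelope transition state of the (E)-ion the C2 aryl, the C3 methyl (trans to it because of the anti C2/C3 pair) and the C5 aryl are all pseudo-equatorial with H2 and H5 on the same face, which leads to the 2,5-cis ring, and the reaction is kept cold and short because a reversible closure would drain into the all-trans (2,5-trans) isomer. C4 is not left to the closure, in which allylic strain (H3 eclipsing the enol ether double bond, compelling for the Z isomer) should place the side chain trans to the C3 methyl as in 12; catalytic DBU then equilibrates this single acidic centre, the formyl group should move off the face that carries both aryl rings and end up trans to the bulky C5 aryl and next to the smaller methyl (13), remaining 12 is separated and resubmitted, and β-elimination of O1 is held back because the C5–O1 bond lies nearly orthogonal to the enolate π system (reverse of a 5-endo-trig closure). The step further needs O–C bonding before C–C bonding and an intact C2–C3 bond: high dilution and slow addition of TMSOTf favour the tethered closure over intermolecular aldol-type attack on silylated 9, and the 2-oxonia-Cope shift that could scramble C2 and C3 is polarity-mismatched since it would have to join C5 to the oxygen-bearing enol ether carbon.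

Step 7
Reactants: 13 4-formyltetrahydrofuran
Product: 14 (2S,3S,4S,5R)-4-hydroxymethyl analogue of 13
Conditions: NaBH4, MeOH–THF, 0 °C
Reagents that add atoms: none
Why: Borohydride 1,2-reduction of the only carbonyl group is fast at 0 °C, so C4 keeps the configuration reached in step 6 (the descriptor changes by priority only).

Step 8
Reactants: 14 primary alcohol
Product: 15 methanesulfonate of 14
Conditions: MsCl, Et3N, CH2Cl2, 0 °C
Reagents that add atoms: methanesulfonyl chloride, CS(=O)(=O)Cl
Why: Sulfonylation of the only hydroxyl group under mild basic conditions involves no stereocentre and leaves the acid-sensitive benzylic ring ethers alone.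

Step 9
Reactants: 15 primary mesylate
Product: 16 (2S,3S,4R,5R)-5-(4-benzyloxy-3,5-dimethoxyphenyl)-2-(3,4-dimethoxyphenyl)-3,4-dimethyltetrahydrofuran
Conditions: LiEt3BH, THF, 0 °C to rt
Reagents that add atoms: none
Why: SN2 displacement of a primary sulfonate by triethylborohydride, a hydride nucleophile strong enough for a β-branched carbon, takes place at the exocyclic carbon, so C4 is untouched and the aryl, benzyl and ring ethers are inert.

Step 10
Reactants: 16 O-benzyl ether of the target
Product: 17 target, (2S,3S,4R,5R)-2-(3,4-dimethoxyphenyl)-5-(4-hydroxy-3,5-dimethoxyphenyl)-3,4-dimethyltetrahydrofuran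
Conditions: H2 (1 atm), 10% Pd/C, EtOAc, rt, stopped at full conversion
Reagents that add atoms: none
Why: Catalytic hydrogenolysis should cleave the unhindered aryl benzyl ether well before the two hindered secondary ring C–O bonds at 1 atm in a non-acidic solvent, and no stereocentre is touched.

**Compound list**
1 | veratraldehyde | COc1ccc(C=O)cc1OC | starting material
2 | (E)-crotylboronic acid pinacol ester | C/C=C/CB1OC(C)(C)C(C)(C)O1 | starting material
3 | (1S,2S)-1-(3,4-dimethoxyphenyl)-2-methylbut-3-en-1-ol | COc1ccc([C@@H](O)[C@@H](C)C=C)cc1OC | intermediate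
4 | triethylsilyl ether of 3 | COc1ccc([C@@H](O[Si](CC)(CC)CC)[C@@H](C)C=C)cc1OC | intermediate
5 | (2R,3S)-3-(3,4-dimethoxyphenyl)-2-methyl-3-(triethylsilyloxy)propanal | COc1ccc([C@@H](O[Si](CC)(CC)CC)[C@@H](C)C=O)cc1OC | intermediate
6 | (methoxymethyl)triphenylphosphonium chloride | COC[P+](c1ccccc1)(c1ccccc1)c1ccccc1.[Cl-] | starting material
7 | (1S,2S)-1-(3,4-dimethoxyphenyl)-4-methoxy-2-methylbut-3-enyl triethylsilyl ether (E/Z mixture, E drawn) | COc1ccc([C@@H](O[Si](CC)(CC)CC)[C@@H](C)/C=C/OC)cc1OC | intermediate
8 | syringaldehyde | COc1cc(C=O)cc(OC)c1O | starting material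
9 | O-benzylsyringaldehyde | COc1cc(C=O)cc(OC)c1OCc1ccccc1 | intermediate
10 | (E)-oxocarbenium triflate (C5=O1+), not isolated | COc1ccc([C@@H](/[O+]=C/c2cc(OC)c(OCc3ccccc3)c(OC)c2)[C@@H](C)/C=C/OC)cc1OC.[O-]S(=O)(=O)C(F)(F)F | intermediate
11 | cyclised methoxycarbenium triflate (2,5-cis, side chain trans to C3 methyl), not isolated | COc1ccc([C@H]2O[C@@H](c3cc(OC)c(OCc4ccccc4)c(OC)c3)[C@@H](C=[O+]C)[C@@H]2C)cc1OC.[O-]S(=O)(=O)C(F)(F)F | intermediate
12 | (2S,3S,4S,5R)-4-epi-aldehyde (formyl cis to C5 aryl), not isolated | COc1ccc([C@H]2O[C@@H](c3cc(OC)c(OCc4ccccc4)c(OC)c3)[C@@H](C=O)[C@@H]2C)cc1OC | intermediate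
13 | (2S,3S,4R,5R)-5-(4-benzyloxy-3,5-dimethoxyphenyl)-2-(3,4-dimethoxyphenyl)-4-formyl-3-methyltetrahydrofuran | COc1ccc([C@H]2O[C@@H](c3cc(OC)c(OCc4ccccc4)c(OC)c3)[C@H](C=O)[C@@H]2C)cc1OC | intermediate
14 | (2S,3S,4S,5R)-4-hydroxymethyl compound | COc1ccc([C@H]2O[C@@H](c3cc(OC)c(OCc4ccccc4)c(OC)c3)[C@H](CO)[C@@H]2C)cc1OC | intermediate
15 | methanesulfonate of 14 | COc1ccc([C@H]2O[C@@H](c3cc(OC)c(OCc4ccccc4)c(OC)c3)[C@H](COS(C)(=O)=O)[C@@H]2C)cc1OC | intermediate
16 | O-benzyl ether of the target | COc1ccc([C@H]2O[C@@H](c3cc(OC)c(OCc4ccccc4)c(OC)c3)[C@H](C)[C@@H]2C)cc1OC | intermediate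
17 | CNP0326872.1, (2S,3S,4R,5R)-2-(3,4-dimethoxyphenyl)-5-(4-hydroxy-3,5-dimethoxyphenyl)-3,4-dimethyltetrahydrofuran | COc1ccc([C@H]2O[C@@H](c3cc(OC)c(O)c(OC)c3)[C@H](C)[C@@H]2C)cc1OC | target

Total step count: 10. Longest linear sequence: 9 (steps 1–4 and 6–10, from veratraldehyde).

**Steps most likely to fail**

Step 6. Four processes could defeat this step:
- The enol ether may be used up before the tethered ion exists, either by loss of the silyl group and acid-triggered self-acetalisation or by intermolecular aldol-type attack on the activated aldehyde.
- The hindered silyl ether may ionise too slowly.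
- Facial selectivity at C5 may erode if the closure turns reversible.
- The C4 equilibrium may lie less far on the wanted side than expected.

Fallback, from 1 back to 13: the nucleophile is changed to an enol carbamate. It is much less basic and nucleophilic than a methyl enol ether, it tolerates a free hydroxyl group and a Lewis acid, and it belongs to the substrate class for which this condensation is established. (E)-But-2-en-1-ol is carbamoylated (iPr2NCOCl, pyridine) to (E)-but-2-enyl N,N-diisopropylcarbamate F1. An asymmetric homoaldol reaction follows: n-BuLi with the sparteine antipode that leads to the 3S,4S series, crystallisation-driven resolution of the lithio species, exchange with Ti(OiPr)4, then 1. This gives (1Z,3S,4S)-4-(3,4-dimethoxyphenyl)-4-hydroxy-3-methylbut-1-enyl N,N-diisopropylcarbamate F2. F2 and 9 with BF3·OEt2 in CH2Cl2 (−78 to 0 °C) close the same ring through the same two bonds with loss of the carbamoyl group. The DBU treatment of step 6 then leads to 13.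

Step 10. Hydrogenolysis may not stop at the aryl benzyl ether and may open the ring at the doubly activated C2–O1 or C5–O1 bond.

Fallback, from 8 to 17: the phenol is carried as a pivalate that falls in the hydride step, so no hydrogenation is needed. Compound 8 is acylated (PivCl, Et3N, DMAP) to 4-formyl-2,6-dimethoxyphenyl pivalate F3. F3 and 7 under the conditions of step 6 give the pivalate-protected 4-formyltetrahydrofuran F4. NaBH4 gives the pivalate-protected primary alcohol F5, and MsCl/Et3N gives the pivalate-protected mesylate F6. LiAlH4 in THF (rt to reflux) then displaces the mesylate and cleaves the ester in one flask to give 17.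

Step 4. The basic ylide may epimerise C3 of aldehyde 5 or trigger β-elimination of silanolate, and the acid-labile enol ether may be lost during purification.

Fallback, from 4 back to 7: aldehyde 5 is bypassed altogether. Cross metathesis of 4 with vinylboronic acid pinacol ester (Hoveyda–Grubbs II, CH2Cl2, reflux) gives the (E)-alkenylboronic acid pinacol ester F7. Copper-mediated Chan–Lam-type C–O coupling with methanol (Cu(OAc)2, Et3N, MeOH, air, rt) proceeds with retention of alkene geometry and gives 7 as the pure E isomer.

**Further compounds**
F1 | step 6 | (E)-but-2-enyl N,N-diisopropylcarbamate | C/C=C/COC(=O)N(C(C)C)C(C)C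
F2 | step 6 | (1Z,3S,4S)-4-(3,4-dimethoxyphenyl)-4-hydroxy-3-methylbut-1-enyl N,N-diisopropylcarbamate | COc1ccc([C@@H](O)[C@@H](C)/C=C\OC(=O)N(C(C)C)C(C)C)cc1OC
F3 | step 10 | 4-formyl-2,6-dimethoxyphenyl pivalate | COc1cc(C=O)cc(OC)c1OC(=O)C(C)(C)C
F4 | step 10 | pivalate-protected 4-formyltetrahydrofuran (2S,3S,4R,5R) | COc1ccc([C@H]2O[C@@H](c3cc(OC)c(OC(=O)C(C)(C)C)c(OC)c3)[C@H](C=O)[C@@H]2C)cc1OC
F5 | step 10 | pivalate-protected primary alcohol (2S,3S,4S,5R) | COc1ccc([C@H]2O[C@@H](c3cc(OC)c(OC(=O)C(C)(C)C)c(OC)c3)[C@H](CO)[C@@H]2C)cc1OC
F6 | step 10 | pivalate-protected mesylate (2S,3S,4S,5R) | COc1ccc([C@H]2O[C@@H](c3cc(OC)c(OC(=O)C(C)(C)C)c(OC)c3)[C@H](COS(C)(=O)=O)[C@@H]2C)cc1OC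
F7 | step 4 | (E)-alkenylboronic acid pinacol ester of the TES-protected C2–C4 unit | COc1ccc([C@@H](O[Si](CC)(CC)CC)[C@@H](C)/C=C/B2OC(C)(C)C(C)(C)O2)cc1OC
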